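**Retrosynthetic overview**
- The C2–Br and C3–CHO groups come from a POBr3/DMF bromoformylation of 5,6-dibromo-1-methyloxindole. This oxindole is reached from an N-sulfonyl-5,6-dibromoindoline by aromatisation, N-desulfonylation, N-methylation and C2 oxidation.
- The strategy rests on the vicinal C5–Br/C6–Br pair of the benzene ring, which is a latent bis(trimethylsilyl)acetylene (two ipso-bromodesilylations). C3a–C4 and C7–C7a are the two alkynes of a 1,6-diyne tethered through N1–C2–C3.
- Key disconnection: C3a–C7a, C4–C5 and C6–C7 by a cobalt [2+2+2] cocyclisation. The five-membered nitrogen ring and the benzene ring are formed together in this one step; no other ring-forming step is needed.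
- The ynamide diyne comes from but-3-yn-1-amine by tosylation, N-alkynylation with a silylethynyl iodonium salt made from the same disilylalkyne, and desilylation.

Key step: step 5

Remark: amine 1 is used as the free base; if it is bought as the hydrochloride, one further equivalent of Et3N is used in step 1.

**Route**

Step 1
Reactants: 1 but-3-yn-1-amine; 2 4-methylbenzenesulfonyl chloride
Product: 3 N-(but-3-yn-1-yl)-4-methylbenzenesulfonamide
Conditions: Et3N (1.5 equiv), CH2Cl2, 0 °C to rt
Reagents that add atoms: none
Why: N-sulfonylation of a primary amine with a sulfonyl chloride (Hinsberg-type tosylation) is fast and selective, and the terminal alkyne is inert to Et3N.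

Step 2
Reactants: 4 bis(trimethylsilyl)acetylene
Product: 5 phenyl[(trimethylsilyl)ethynyl]iodonium trifluoromethanesulfonate
Conditions: PhI(OAc)2 (1.0 equiv), (CF3SO2)2O (0.5 equiv), CH2Cl2, 0 °C; then 4 (1.0 equiv), 0 °C to rt; precipitation with Et2O
Reagents that add atoms: (diacetoxyiodo)benzene CC(=O)OI(OC(C)=O)c1ccccc1; trifluoromethanesulfonic anhydride O=S(=O)(OS(=O)(=O)C(F)(F)F)C(F)(F)F
Why: The iodine triflate species formed from PhI(OAc)2 and the anhydride replaces one silyl group of the alkyne by phenyliodonium (silicon-to-iodine exchange, the standard preparation of alkynyl(phenyl)iodonium triflates from alkynylsilanes), and the second silyl group stays because the iodonium alkyne is strongly deactivated.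

Step 3
Reactants: 3 N-(but-3-yn-1-yl)-4-methylbenzenesulfonamide; 5 phenyl[(trimethylsilyl)ethynyl]iodonium trifluoromethanesulfonate
Product: 6 N-(but-3-yn-1-yl)-4-methyl-N-[(trimethylsilyl)ethynyl]benzenesulfonamide
Conditions: KN(SiMe3)2 (1.0 equiv), toluene, 0 °C; then 5 (1.2 equiv), 0 °C to rt
Reagents that add atoms: none
Why: The potassium sulfonamide adds to the β-carbon of the alkynyliodonium salt, iodobenzene leaves to give an alkylidene carbene and a fast 1,2-shift gives the ynamide (N-alkynylation of sulfonamide anions with alkynyliodonium salts), while one equivalent of base removes only the N–H, which is far more acidic than the alkyne C–H.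

Step 4
Reactants: 6 N-(but-3-yn-1-yl)-4-methyl-N-[(trimethylsilyl)ethynyl]benzenesulfonamide
Product: 7 N-(but-3-yn-1-yl)-N-ethynyl-4-methylbenzenesulfonamide
Conditions: Bu4NF (1.1 equiv), wet THF, 0 °C, short reaction time
Reagents that add atoms: none
Why: Fluoride cleaves the C(sp)–Si bond under mild conditions (protodesilylation of a silylalkyne), and the sulfonyl group keeps the terminal ynamide stable to this brief treatment.

Step 5
Reactants: 7 N-(but-3-yn-1-yl)-N-ethynyl-4-methylbenzenesulfonamide; 4 bis(trimethylsilyl)acetylene
Product: 8 1-tosyl-5,6-bis(trimethylsilyl)indoline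
Conditions: CpCo(CO)2 (15 mol %), 4 as solvent (large excess), reflux (about 135 °C), visible-light irradiation, 7 added by syringe pump over about 10 h; excess 4 recovered by distillation
Reagents that add atoms: none
Why: Loss of CO from CpCo(CO)2 (monovalent cobalt) frees the CpCo fragment, which binds both alkynes of 7 and couples their internal carbons oxidatively to a bicyclic cobaltacyclopentadiene (trivalent cobalt), forming C3a–C7a. This metal-templated oxidative cyclisation of the 1,6-diyne closes the five-membered nitrogen ring, with N1–C2–C3 as the three-atom tether. Alkyne 4 then coordinates and inserts into a Co–C bond, and reductive elimination forms C4–C5 and C6–C7, so the benzene ring is closed in a formal [2+2+2] cycloaddition and CpCo is returned. The closest known reactions are the cobalt-mediated cocyclisation of α,ω-diynes with bis(trimethylsilyl)acetylene and the cyclotrimerisation of N-sulfonyl ynamide diynes to indolines. No stereocentre is formed. The step needs cross-cyclisation to beat self-oligomerisation of 7; this is secured by using 4 as solvent (it is too hindered to trimerise itself) with slow addition of 7, while the symmetry of 4 removes any regiochemical question and the sulfonyl group keeps the ynamide stable enough to survive.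

Step 6
Reactants: 8 1-tosyl-5,6-bis(trimethylsilyl)indoline
Product: 9 5,6-dibromo-1-tosylindoline
Conditions: Br2 (2.3 equiv), pyridine (0.2 equiv), CH2Cl2, 0 °C to rt, dark; aq. Na2S2O3
Reagents that add atoms: bromine BrBr
Why: Electrophilic ipso-bromodesilylation places bromine only at C5 and C6, because bromine attacks each silicon-bearing carbon and the β-silyl-stabilised arenium ion loses Me3SiBr faster than a proton could be lost from C4 or C7, and the N-sulfonylindoline has no enamine-type position to compete.

Step 7
Reactants: 9 5,6-dibromo-1-tosylindoline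
Product: 11 5,6-dibromo-1-tosyl-1H-indole, via 3,5,6-tribromo-1-tosylindoline 10 (not isolated)
Conditions: NBS (1.05 equiv), AIBN (5 mol %), PhCF3, 85 °C; then DBU (1.5 equiv), 0 °C to rt
Reagents that add atoms: none
Why: Wohl–Ziegler bromination at the benzylic C3–H followed by DBU-induced E2 loss of HBr aromatises the five-membered ring with the sulfonyl group still on nitrogen, and this oxidative aromatisation is chosen over a sulfinate elimination with KOtBu in DMSO because that medium converts aryl bromides into arynes.

Step 8
Reactants: 11 5,6-dibromo-1-tosyl-1H-indole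
Product: 12 5,6-dibromo-1H-indole
Conditions: Cs2CO3 (3 equiv), THF/MeOH, rt to 50 °C
Reagents that add atoms: none
Why: Methoxide formed from Cs2CO3 in methanol attacks sulfur and releases the indolide (nucleophilic N-desulfonylation of an N-sulfonylindole), which the two bromine atoms make easier, and aryl bromides are inert to this mild base.

Step 9
Reactants: 12 5,6-dibromo-1H-indole
Product: 13 5,6-dibromo-1-methyl-1H-indole
Conditions: NaH (1.2 equiv), DMF, 0 °C; then MeI (1.3 equiv), 0 °C to rt
Reagents that add atoms: iodomethane CI
Why: Deprotonation of the indole N–H with NaH and SN2 reaction of the indolide with iodomethane in DMF give clean N-methylation (standard indole N-alkylation).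

Step 10
Reactants: 13 5,6-dibromo-1-methyl-1H-indole
Product: 14 3,3,5,6-tetrabromo-1-methylindolin-2-one
Conditions: NBS (3.1 equiv), t-BuOH/THF/H2O, rt
Reagents that add atoms: N-bromosuccinimide O=C1CCC(=O)N1Br; water O
Why: Two electrophilic brominations at C3 give the 3,3-dibromo-3H-indolium ion and water adds at C2 to give the 3,3-dibromooxindole (oxidation of indoles to oxindoles with NBS in aqueous tert-butanol), while the dibrominated benzene ring is too deactivated to be brominated further.

Step 11
Reactants: 14 3,3,5,6-tetrabromo-1-methylindolin-2-one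
Product: 15 5,6-dibromo-1-methylindolin-2-one
Conditions: Zn dust (10 equiv), AcOH/THF, rt
Reagents that add atoms: none
Why: Zinc in acetic acid reduces the two C–Br bonds alpha to the lactam carbonyl through the zinc enolate (reductive dehalogenation of an α-halo carbonyl compound) and leaves the aryl bromides untouched.

Step 12
Reactants: 15 5,6-dibromo-1-methylindolin-2-one
Product: 17 2,5,6-tribromo-1-methyl-1H-indole-3-carbaldehyde, via iminium bromide 16 (not isolated)
Conditions: POBr3 (2.5 equiv), DMF (3 equiv), CH2Cl2, 0 °C to reflux; then ice, aq. NaHCO3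
Reagents that add atoms: N,N-dimethylformamide CN(C)C=O; phosphorus oxybromide O=P(Br)(Br)Br; water O
Why: In this Vilsmeier–Haack–Arnold haloformylation the bromoiminium salt from DMF and POBr3 formylates C3 of the oxindole enol and turns the lactam C2–O into C2–Br with aromatisation to the indole, and aqueous work-up hydrolyses iminium ion 16 to the aldehyde.

**Compound list**
1 | but-3-yn-1-amine | NCCC#C | starting material
2 | 4-methylbenzenesulfonyl chloride | Cc1ccc(cc1)S(=O)(=O)Cl | starting material
3 | N-(but-3-yn-1-yl)-4-methylbenzenesulfonamide | Cc1ccc(cc1)S(=O)(=O)NCCC#C | intermediate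
4 | bis(trimethylsilyl)acetylene | C[Si](C)(C)C#C[Si](C)(C)C | starting material
5 | phenyl[(trimethylsilyl)ethynyl]iodonium trifluoromethanesulfonate | C[Si](C)(C)C#C[I+]c1ccccc1.[O-]S(=O)(=O)C(F)(F)F | intermediate
6 | N-(but-3-yn-1-yl)-4-methyl-N-[(trimethylsilyl)ethynyl]benzenesulfonamide | Cc1ccc(cc1)S(=O)(=O)N(CCC#C)C#C[Si](C)(C)C | intermediate
7 | N-(but-3-yn-1-yl)-N-ethynyl-4-methylbenzenesulfonamide | C#CN(CCC#C)S(=O)(=O)c1ccc(C)cc1 | intermediate
8 | 1-tosyl-5,6-bis(trimethylsilyl)indoline | Cc1ccc(cc1)S(=O)(=O)N1CCc2cc([Si](C)(C)C)c([Si](C)(C)C)cc21 | intermediate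
9 | 5,6-dibromo-1-tosylindoline | Cc1ccc(cc1)S(=O)(=O)N1CCc2cc(Br)c(Br)cc21 | intermediate
10 | 3,5,6-tribromo-1-tosylindoline (racemic at C3) | Cc1ccc(cc1)S(=O)(=O)N1CC(Br)c2cc(Br)c(Br)cc21 | intermediate
11 | 5,6-dibromo-1-tosyl-1H-indole | Cc1ccc(cc1)S(=O)(=O)n1ccc2cc(Br)c(Br)cc21 | intermediate
12 | 5,6-dibromo-1H-indole | Brc1cc2cc[nH]c2cc1Br | intermediate
13 | 5,6-dibromo-1-methyl-1H-indole | Cn1ccc2cc(Br)c(Br)cc21 | intermediate
14 | 3,3,5,6-tetrabromo-1-methylindolin-2-one | CN1C(=O)C(Br)(Br)c2cc(Br)c(Br)cc21 | intermediate
15 | 5,6-dibromo-1-methylindolin-2-one | CN1C(=O)Cc2cc(Br)c(Br)cc21 | intermediate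
16 | N-[(2,5,6-tribromo-1-methyl-1H-indol-3-yl)methylidene]-N-methylmethanaminium bromide | C[N+](C)=Cc1c(Br)n(C)c2cc(Br)c(Br)cc12.[Br-] | intermediate
17 | 2,5,6-tribromo-1-methyl-1H-indole-3-carbaldehyde | Cn1c(Br)c(C=O)c2cc(Br)c(Br)cc21 | target

**Step count**
Total: 12 steps. Longest linear sequence: 11 steps (steps 1 and 3 to 12; step 2 is a one-step side branch that joins at step 3).

**Steps most likely to fail**

Step 5. The diyne may oligomerise or decompose thermally faster than the hindered disilylalkyne intercepts the cobaltacycle. The fallback sets out from 7 and changes both the alkyne partner and the metal. Cocyclisation of 7 with bis(pinacolatoboryl)acetylene (CC1(C)OB(OC1(C)C)C#CB1OC(C)(C)C(C)(C)O1) under Cp*RuCl(cod) in 1,2-dichloroethane at room temperature should give 1-tosyl-5,6-bis(4,4,5,5-tetramethyl-1,3,2-dioxaborolan-2-yl)indoline F1. Bromodeboronation of both C–B bonds with CuBr2 in MeOH/H2O at 80 °C then leads to 9, where the route is rejoined.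

Step 6. The second ipso-substitution may stall once the first bromine has deactivated the ring, so that C–H bromination at C7 or protodesilylation by adventitious HBr takes over. The fallback sets out from 8 and uses iododesilylation with ICl in CH2Cl2 at 0 °C, which is expected to run to completion on vicinal disilylarenes and should give 5,6-diiodo-1-tosylindoline F2. Copper-mediated aromatic halogen exchange with excess CuBr in DMF at about 140 °C then converts both C–I bonds into C–Br bonds and returns to 9.

Step 7. Bromine formed in the radical chain may brominate C3 of the newly formed N-sulfonylindole, or hydrogen abstraction from the tolyl methyl group may compete, giving mixtures. The fallback sets out from 9 and removes the sulfonyl group first: acidolysis of the N-aryl sulfonamide with CF3SO3H in 1,2-dichloroethane at about 90 °C should give 5,6-dibromoindoline F3. Dehydrogenation of this free indoline with activated MnO2 in toluene then gives 12, where the route is rejoined with 11 skipped.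

**Further compounds**
F1 | step 5 | 1-tosyl-5,6-bis(4,4,5,5-tetramethyl-1,3,2-dioxaborolan-2-yl)indoline | Cc1ccc(cc1)S(=O)(=O)N1CCc2cc(B3OC(C)(C)C(C)(C)O3)c(B3OC(C)(C)C(C)(C)O3)cc21
F2 | step 6 | 5,6-diiodo-1-tosylindoline | Cc1ccc(cc1)S(=O)(=O)N1CCc2cc(I)c(I)cc21
F3 | step 7 | 5,6-dibromoindoline | Brc1cc2CCNc2cc1Br
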